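The earlier runs and the new flask stem from a simulated flask with constants of no real substance.

Free catalyst is the species to watch in these flasks, and you watch it through the product curve.

| flask | starting material | partner | free catalyst | product | time |
|---|---|---|---|---|---|
| south | 0.100 M | 0.150 M | 2.00 × 10⁻⁴ M |  |  |
| south-west | 0.100 M | 0.150 M | 2.00 × 10⁻⁴ M | 0.0500 M |  |
| east | 0.100 M | 0.150 M | 3.00 × 10⁻⁴ M |  |  |
| south-east | 0.100 M | 0.220 M | 2.00 × 10⁻⁴ M |  |  |
| north-west | 0.0500 M | 0.100 M | 2.00 × 10⁻⁴ M |  | 11 min |

- south run (time / min: [product] / M): 0.44: 0.0099; 0.98: 0.0197; 2.2: 0.0359; 4.9: 0.0577; 11: 0.0751
- south-west run (time / min: [product] / M): 0.44: 0.0596; 0.98: 0.0695; 2.2: 0.0873; 4.9: 0.1069; 11: 0.1255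
- east run (time / min: [product] / M): 0.44: 0.0142; 0.98: 0.0271; 2.2: 0.0484; 4.9: 0.0722; 11: 0.0871
- south-east run (time / min: [product] / M): 0.44: 0.0084; 0.98: 0.0197; 2.2: 0.0371; 4.9: 0.0564; 11: 0.0746

(readings scatter by 5 × 10⁻⁴ M)

- Overall: starting material + partner -> product, with free catalyst as catalyst.
- Constant volume, constant temperature.
- Bound and free are read together.
- "The second partner" is partner.
- An order is taken over about fifteen percent of the charge, up and down.

1. the exponent of [partner] in the starting rate at the charge of the south run (at the point where two percent of the starting material have become product)
2. the exponent of [free catalyst] in the starting rate at the charge of the south run (at the point where two percent of the starting material have become product)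
3. product in the north-west run at 11 min, as a share of the starting material charged

In the south run partner stands at 1.50 times the starting material, so the bench rule is to treat that run as pseudo-first-order, with one rate constant. Call x the natural log of [starting material] charged over [starting material] remaining, with the remainder taken as charge minus product. Over the first 2.2 min of the south run, x climbs at 0.202 min⁻¹. Held steady, that slope gives 89.2% at 11 min, but the south reading is 75.1%.

The rule stops there. Between 4.9 min and 11 min the south slope is 0.0869 min⁻¹, so early over late is 2.32. The south-east run, with 1.47 times the partner, reads 0.0746 M at 11 min against 0.0751 M in south, a gap of 0.500 mM with a scatter of 5 × 10⁻⁴ M. By 11 min the south-west run makes 0.0755 M on top of its charged product. I read the slope as following the clock, and as free catalyst being lost.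

Now divide one rate by the other, so that time drops out. The south slope carried back to the start is 0.232 min⁻¹, and the fall of the slope between the two stretches gives a loss rate of 0.123 min⁻¹. Their ratio, 1.88, is my catalyst budget: the x that a charge of free catalyst holds, paid out as that catalyst is lost. So on this reckoning, with the loss taken as first order, x is the budget times the share lost by that time.

For north-west I carry over the south budget and the south loss rate, though its partner charge of 0.100 M lies below the other runs. By 11 min the reckoned share lost is 74.2%, so my estimate of x is 1.39 and of product 75.1% of the charge. From x over the first 2.2 min, I read an exponent of 0.109 for partner and 0.980 for free catalyst.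

The forecast gives 0 for partner, 0.97 for free catalyst and 75% for north-west, reasoning that “A first-order run gives the same fractional conversion from any charge”. It differs from my reckoning on the partner exponent.

The flask gives 0.14 for partner, 1.0 for free catalyst and 75.5% for north-west.

    free catalyst + partner ⇌ catalyst-reagent complex, settled at all times (9.640 M⁻¹)
    catalyst-reagent complex + starting material → product + free catalyst (3402 M⁻¹ min⁻¹)
    free catalyst + partner → spent catalyst + partner (2.256 M⁻¹ min⁻¹)
    starting material + partner ⇌ idle substrate-reagent adduct, settled at all times (4.540 M⁻¹)

The north-west result is an x of 1.41, against the 1.39 I reckoned from the budget. Scaled by free catalyst to 2.82 for the east run, the budget puts product at half of the charge at 2.29 min, and the east run gets there at 2.30 min. In north-west, the main reason product falls short is the turning of free catalyst + partner into spent catalyst + partner: with that step removed, product at 11 min rises from 75.5% to 89.0%.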